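The quinone ring is read as an oxidised 2-methylresorcinol, and its ring C=C together with the exocyclic C=CH2 as a 2,3-disubstituted butadiene. The six-membered carbocycle is cut into a four-carbon unit, C(OMe)–C(Me)–C(=O)–CH, held as a strained 4-chlorocyclobutenone, and a two-carbon unit, the side-chain-bearing carbon and its carbonyl neighbour, held as the C(Sn)=CH2 end of a 2-stannyl-1,3-diene that already carries the (S)-carbinol. One palladium-catalysed operation joins the ring CH to the side-chain-bearing carbon (Stille coupling) and, through 4π ring opening and 6π closure of a dienylketene, the future methoxy carbon to the future carbonyl carbon. O-Methylation, esterification, loss of tert-butyl and Teuber oxidation finish.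

Key step: step 8

Remark: di-tert-butyl squarate, 4-methylpent-3-enoic acid, 1,4-dichlorobut-2-yne and angelic acid are taken as catalogue compounds.

Step 1
Reactants: 1 di-tert-butyl squarate (3,4-di-tert-butoxycyclobut-3-ene-1,2-dione)
Product: 3 3-tert-butoxy-4-methylcyclobut-3-ene-1,2-dione, via lithium alkoxide adduct 2 (not isolated)
Conditions: MeLi, THF, −78 °C; then (CF3CO)2O, −78 °C → rt; aq NaHCO3
Reagents that add atoms: methyllithium, [Li]C
Why: 1,2-addition of MeLi to one squarate carbonyl gives the tertiary alkoxide 2, whose trifluoroacetate should ionise with help of the enol ether and shed one tert-butyl group to leave the vinylogous ester dione (the standard squarate route to 3-alkoxy-4-alkylcyclobutenediones).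

Step 2
Reactants: 3 3-tert-butoxy-4-methylcyclobut-3-ene-1,2-dione
Product: 4 3-tert-butoxy-4-hydroxy-2-methylcyclobut-2-en-1-one (racemic)
Conditions: LiAlH(OtBu)3, THF, −78 → −20 °C; aq potassium sodium tartrate
Reagents that add atoms: none
Why: the carbonyl next to C–OtBu is not part of the vinylogous ester and is the more electrophilic one, so the bulky hydride should reduce it alone (regioselective 1,2-reduction); the new carbinol centre is racemic and is erased in step 8.

Step 3
Reactants: 4 3-tert-butoxy-4-hydroxy-2-methylcyclobut-2-en-1-one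
Product: 5 3-tert-butoxy-4-chloro-2-methylcyclobut-2-en-1-one (racemic)
Conditions: PPh3, CCl4, CH2Cl2, 0 °C → rt
Reagents that add atoms: carbon tetrachloride, ClC(Cl)(Cl)Cl
Why: Appel chlorination replaces the activated (allylic, α-keto) hydroxyl by chloride under neutral conditions that spare the acid-labile tert-butyl vinylogous ester; substitution at C4 keeps the enol ether conjugated with the ketone.

Step 4
Reactants: 6 4-methylpent-3-enoic acid
Product: 7 N-methoxy-N,4-dimethylpent-3-enamide
Conditions: 1,1'-carbonyldiimidazole, CH2Cl2, rt; then MeNH(OMe)·HCl, rt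
Reagents that add atoms: N,O-dimethylhydroxylamine hydrochloride, CNOC.Cl
Why: acyl imidazole formation and aminolysis (Weinreb amide synthesis) run under near-neutral conditions that should keep the β,γ-double bond out of conjugation.

Step 5
Reactants: 8 1,4-dichlorobut-2-yne
Product: 9 2,3-bis(trimethylstannyl)buta-1,3-diene
Conditions: Me3SnLi (from Me3SnCl and Li, THF, 0 °C), THF, −78 °C → rt
Reagents that add atoms: trimethyltin chloride, C[Sn](C)(C)Cl (turned in the flask by lithium into trimethylstannyllithium, [Li][Sn](C)(C)C)
Why: two successive SN2' substitutions by the stannyl anion (propargylic chloride to allenylmethyl chloride to 1,3-diene) should give the distannylbutadiene, a known preparation of this reagent.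

Step 6
Reactants: 9 2,3-bis(trimethylstannyl)buta-1,3-diene and 7 N-methoxy-N,4-dimethylpent-3-enamide
Product: 11 7-methyl-3-methylidene-2-(trimethylstannyl)octa-1,6-dien-4-one, via dienyllithium 10 (not isolated)
Conditions: MeLi (1.0 equiv), THF, −78 °C; then 7, −78 °C; AcOH, −78 °C
Reagents that add atoms: none
Why: tin–lithium exchange with one equivalent of MeLi gives the mono-lithio diene 10, and its addition to the amide stops at the chelated tetrahedral intermediate (Weinreb ketone synthesis), which the cold acetic acid quench releases as the α-methylene ketone.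

Step 7
Reactants: 11 7-methyl-3-methylidene-2-(trimethylstannyl)octa-1,6-dien-4-one
Product: 12 (4S)-7-methyl-3-methylidene-2-(trimethylstannyl)octa-1,6-dien-4-ol
Conditions: (R)-2-methyl-CBS-oxazaborolidine (20 mol %), catecholborane, toluene, −78 °C
Reagents that add atoms: none
Why: Corey–Bakshi–Shibata reduction, in which the branched dienyl group acts as the large and the CH2 chain as the small substituent, so the (R)-catalyst should deliver hydride to the face that gives the (S)-alcohol; at −78 °C only 1,2-reduction is expected.

Step 8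
Reactants: 5 3-tert-butoxy-4-chloro-2-methylcyclobut-2-en-1-one and 12 (4S)-7-methyl-3-methylidene-2-(trimethylstannyl)octa-1,6-dien-4-ol
Product: 16 3-tert-butoxy-5-[(3S)-3-hydroxy-6-methylhepta-1,5-dien-2-yl]-2-methylphenol, via 4-dienylcyclobutenone 13 (not isolated), via dienylketene 14 (not isolated), via cyclohexa-2,4-dienone 15 (not isolated)
Conditions: Pd2(dba)3 (tris(dibenzylideneacetone)dipalladium, 2.5 mol %), tri(2-furyl)phosphine (10 mol %), 1,4-dioxane, 50 °C, then 100 °C; aq KF
Reagents that add atoms: none
Why: Oxidative addition of zerovalent palladium into the allylic C–Cl bond of 5, transfer of the dienyl group of 12 from tin and reductive elimination join the CHCl carbon to the tin-bearing carbon (Stille coupling) and give 13; strain-releasing conrotatory 4π ring opening gives dienylketene 14, disrotatory 6π electrocyclisation joins the ketene carbon to the terminal CH2 of the former vinylstannane, and enolisation of 15 gives the phenol. The closest known reaction type is the palladium-catalysed coupling of 4-chlorocyclobutenones with alkenylstannanes followed by electrocyclic ring expansion to phenols. The one ring that closes, the six-membered carbocycle, closes by thermal 6π electrocyclisation of a dienylketene. No stereocentre is created: all ring carbons end sp2, the C4 centre of 13 is erased, and the (S)-carbinol from step 7 is a spectator. The step needs coupling at C4 and not at C2 of the oxocyclobutenyl–palladium species (the C2 methyl group and the conjugation kept by C4 coupling secure it), transfer of the dienyl and not a methyl group from tin, and inward rotation of the dienyl group on ring opening, which is secured because opening is reversible and only the ketene with the dienyl group cis to the ketene-bearing carbon can cyclise irreversibly. The substitution pattern of the phenol is fixed by connectivity: OH on the former ketone carbon, methyl and tert-butoxy in the order they have in 5, side chain meta to both oxygens.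

Step 9
Reactants: 16 3-tert-butoxy-5-[(3S)-3-hydroxy-6-methylhepta-1,5-dien-2-yl]-2-methylphenol
Product: 17 (3S)-2-(3-tert-butoxy-5-methoxy-4-methylphenyl)-6-methylhepta-1,5-dien-3-ol
Conditions: MeI, K2CO3, acetone, rt
Reagents that add atoms: iodomethane, CI
Why: Williamson ether synthesis, in which K2CO3 deprotonates only the phenol, so the oxygen that came from the cyclobutenone carbonyl becomes the methoxy group and the secondary alcohol stays free.

Step 10
Reactants: 17 (3S)-2-(3-tert-butoxy-5-methoxy-4-methylphenyl)-6-methylhepta-1,5-dien-3-ol and 18 angelic acid ((2Z)-2-methylbut-2-enoic acid)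
Product: 20 (3S)-2-(3-tert-butoxy-5-methoxy-4-methylphenyl)-6-methylhepta-1,5-dien-3-yl (2Z)-2-methylbut-2-enoate, via mixed anhydride 19 (not isolated)
Conditions: 18, 2,4,6-trichlorobenzoyl chloride, Et3N, toluene, rt; then 17, 75 °C
Reagents that add atoms: none
Why: Yamaguchi esterification through the mixed anhydride without a nucleophilic catalyst, the protocol known to give angelates without Z to E isomerisation; acylation on oxygen leaves the carbinol configuration untouched.

Step 11
Reactants: 20 (3S)-2-(3-tert-butoxy-5-methoxy-4-methylphenyl)-6-methylhepta-1,5-dien-3-yl (2Z)-2-methylbut-2-enoate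
Product: 21 (3S)-2-(3-hydroxy-5-methoxy-4-methylphenyl)-6-methylhepta-1,5-dien-3-yl (2Z)-2-methylbut-2-enoate
Conditions: 85 wt % aq H3PO4, toluene, rt
Reagents that add atoms: none
Why: acidolysis of the aryl tert-butyl ether (loss of the tert-butyl cation as isobutene) with mild aqueous phosphoric acid, conditions known to spare methyl aryl ethers and esters, should free the phenol that lies para to the ring CH next to the methoxy carbon.

Step 12
Reactants: 21 (3S)-2-(3-hydroxy-5-methoxy-4-methylphenyl)-6-methylhepta-1,5-dien-3-yl (2Z)-2-methylbut-2-enoate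
Product: 22 (3S)-2-(5-methoxy-4-methyl-3,6-dioxocyclohexa-1,4-dien-1-yl)-6-methylhepta-1,5-dien-3-yl (2Z)-2-methylbut-2-enoate (target)
Conditions: (KSO3)2NO, KH2PO4 buffer, acetone/H2O, 0 °C → rt
Reagents that add atoms: Fremy's salt (potassium nitrosodisulfonate), [K+].[K+].[O]N(S(=O)(=O)[O-])S(=O)(=O)[O-]
Why: Teuber oxidation, in which Fremy's radical abstracts the phenolic hydrogen, a second equivalent adds at the free para carbon (the former vinylstannane CH2, between OMe and the side chain) and loss of imidodisulfonate should give the para-quinone while esters and alkenes stay inert.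

Compound list
1 | di-tert-butyl squarate (3,4-di-tert-butoxycyclobut-3-ene-1,2-dione) | CC(C)(C)OC1=C(OC(C)(C)C)C(=O)C1=O | starting material
2 | lithium 2,3-di-tert-butoxy-1-methyl-4-oxocyclobut-2-en-1-olate | [Li+].[O-]C1(C)C(OC(C)(C)C)=C(OC(C)(C)C)C1=O | intermediate
3 | 3-tert-butoxy-4-methylcyclobut-3-ene-1,2-dione | CC1=C(OC(C)(C)C)C(=O)C1=O | intermediate
4 | 3-tert-butoxy-4-hydroxy-2-methylcyclobut-2-en-1-one (racemic) | CC1=C(OC(C)(C)C)C(O)C1=O | intermediate
5 | 3-tert-butoxy-4-chloro-2-methylcyclobut-2-en-1-one (racemic) | CC1=C(OC(C)(C)C)C(Cl)C1=O | intermediate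
6 | 4-methylpent-3-enoic acid | CC(C)=CCC(=O)O | starting material
7 | N-methoxy-N,4-dimethylpent-3-enamide | CC(C)=CCC(=O)N(C)OC | intermediate
8 | 1,4-dichlorobut-2-yne | ClCC#CCCl | starting material
9 | 2,3-bis(trimethylstannyl)buta-1,3-diene | C=C([Sn](C)(C)C)C(=C)[Sn](C)(C)C | intermediate
10 | [3-(trimethylstannyl)buta-1,3-dien-2-yl]lithium | [Li]C(=C)C(=C)[Sn](C)(C)C | intermediate
11 | 7-methyl-3-methylidene-2-(trimethylstannyl)octa-1,6-dien-4-one | C=C([Sn](C)(C)C)C(=C)C(=O)CC=C(C)C | intermediate
12 | (4S)-7-methyl-3-methylidene-2-(trimethylstannyl)octa-1,6-dien-4-ol | C=C(C(=C)[Sn](C)(C)C)[C@H](CC=C(C)C)O | intermediate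
13 | 3-tert-butoxy-4-[(4S)-4-hydroxy-7-methyl-3-methylideneocta-1,6-dien-2-yl]-2-methylcyclobut-2-en-1-one (both C4 epimers) | CC1=C(OC(C)(C)C)C(C(=C)C(=C)[C@H](CC=C(C)C)O)C1=O | intermediate
14 | (3E,7S)-3-tert-butoxy-7-hydroxy-2,10-dimethyl-5,6-dimethylideneundeca-1,3,9-trien-1-one (dienylketene, dienyl group cis to the ketene-bearing carbon) | O=C=C(C)/C(OC(C)(C)C)=C\C(=C)C(=C)[C@H](CC=C(C)C)O | intermediate
15 | 3-tert-butoxy-5-[(3S)-3-hydroxy-6-methylhepta-1,5-dien-2-yl]-2-methylcyclohexa-2,4-dien-1-one | CC1=C(OC(C)(C)C)C=C(C(=C)[C@H](CC=C(C)C)O)CC1=O | intermediate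
16 | 3-tert-butoxy-5-[(3S)-3-hydroxy-6-methylhepta-1,5-dien-2-yl]-2-methylphenol | C=C(c1cc(O)c(C)c(OC(C)(C)C)c1)[C@H](CC=C(C)C)O | intermediate
17 | (3S)-2-(3-tert-butoxy-5-methoxy-4-methylphenyl)-6-methylhepta-1,5-dien-3-ol | C=C(c1cc(OC)c(C)c(OC(C)(C)C)c1)[C@H](CC=C(C)C)O | intermediate
18 | angelic acid ((2Z)-2-methylbut-2-enoic acid) | C/C=C(/C)C(=O)O | starting material
19 | (2Z)-2-methylbut-2-enoic 2,4,6-trichlorobenzoic anhydride | C/C=C(/C)C(=O)OC(=O)c1c(Cl)cc(Cl)cc1Cl | intermediate
20 | (3S)-2-(3-tert-butoxy-5-methoxy-4-methylphenyl)-6-methylhepta-1,5-dien-3-yl (2Z)-2-methylbut-2-enoate | C=C(c1cc(OC)c(C)c(OC(C)(C)C)c1)[C@H](CC=C(C)C)OC(=O)/C(C)=C\C | intermediate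
21 | (3S)-2-(3-hydroxy-5-methoxy-4-methylphenyl)-6-methylhepta-1,5-dien-3-yl (2Z)-2-methylbut-2-enoate | C=C(c1cc(OC)c(C)c(O)c1)[C@H](CC=C(C)C)OC(=O)/C(C)=C\C | intermediate
22 | (3S)-2-(5-methoxy-4-methyl-3,6-dioxocyclohexa-1,4-dien-1-yl)-6-methylhepta-1,5-dien-3-yl (2Z)-2-methylbut-2-enoate | C=C(C1=CC(=O)C(C)=C(OC)C1=O)[C@H](CC=C(C)C)OC(=O)/C(C)=C\C | target

Total step count: 12.
Longest linear sequence: 8 steps (1, 2, 3, 8, 9, 10, 11, 12; the branch 5, 6, 7, 8 to 12 is equally long).

Steps most likely to fail

Step 8. What may go wrong: the free allylic hydroxyl may capture the ketene or the organopalladium intermediate, or protonate the carbon–tin bond, and the branched dienyl group may leave tin so slowly that the chloride is lost by reduction or dimerisation. Fallback: the ring is built first and the chain attached afterwards. It sets out from 5 and 9. The same palladium-catalysed coupling and ring expansion, run with an excess of 9, would give 3-tert-butoxy-2-methyl-5-[1-(trimethylstannyl)ethenyl]phenol F1. MeI and K2CO3 would give [1-(3-tert-butoxy-5-methoxy-4-methylphenyl)ethenyl]trimethylstannane F2. Tin–lithium exchange (MeLi, THF, −78 °C) and acylation with 7 would give 2-(3-tert-butoxy-5-methoxy-4-methylphenyl)-6-methylhepta-1,5-dien-3-one F3. Corey–Bakshi–Shibata reduction with the (R)-catalyst and catecholborane would come back to the route at 17.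

Step 11. What may go wrong: under the acid the allylic C–O bond of the angelate may ionise (loss of the ester, erosion of the carbinol configuration) and the acid part may isomerise from Z to E before the tert-butyl group has left. Fallback: the tert-butyl group is removed before any ester is present and the ester is made last. It sets out from 17. Aqueous H3PO4 in toluene would give (3S)-2-(3-hydroxy-5-methoxy-4-methylphenyl)-6-methylhepta-1,5-dien-3-ol F4. (KSO3)2NO would oxidise its phenol to 2-[(3S)-3-hydroxy-6-methylhepta-1,5-dien-2-yl]-6-methoxy-5-methylcyclohexa-2,5-diene-1,4-dione F5. Yamaguchi esterification of the secondary alcohol with 18 (through 19) would come back to the route at 22.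

Step 6. What may go wrong: the basic dienyllithium may deprotonate the doubly activated CH2 of 7 instead of adding, and the α-methylene ketone may suffer conjugate addition or polymerise when it is released. Fallback: addition to the aldehyde, then oxidation. It sets out from 7 and 9. Reduction of 7 with iBu2AlH (THF, −78 °C) would give 4-methylpent-3-enal F6. Addition of 10 (from 9 and MeLi) at −78 °C would give racemic 7-methyl-3-methylidene-2-(trimethylstannyl)octa-1,6-dien-4-ol F7. Dess–Martin oxidation buffered with NaHCO3 would come back to the route at 11.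

Further compounds
F1 | step 8 | 3-tert-butoxy-2-methyl-5-[1-(trimethylstannyl)ethenyl]phenol | C=C(c1cc(O)c(C)c(OC(C)(C)C)c1)[Sn](C)(C)C
F2 | step 8 | [1-(3-tert-butoxy-5-methoxy-4-methylphenyl)ethenyl]trimethylstannane | C=C(c1cc(OC)c(C)c(OC(C)(C)C)c1)[Sn](C)(C)C
F3 | step 8 | 2-(3-tert-butoxy-5-methoxy-4-methylphenyl)-6-methylhepta-1,5-dien-3-one | C=C(c1cc(OC)c(C)c(OC(C)(C)C)c1)C(=O)CC=C(C)C
F4 | step 11 | (3S)-2-(3-hydroxy-5-methoxy-4-methylphenyl)-6-methylhepta-1,5-dien-3-ol | C=C(c1cc(OC)c(C)c(O)c1)[C@H](CC=C(C)C)O
F5 | step 11 | 2-[(3S)-3-hydroxy-6-methylhepta-1,5-dien-2-yl]-6-methoxy-5-methylcyclohexa-2,5-diene-1,4-dione | C=C(C1=CC(=O)C(C)=C(OC)C1=O)[C@H](CC=C(C)C)O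
F6 | step 6 | 4-methylpent-3-enal | CC(C)=CCC=O
F7 | step 6 | racemic 7-methyl-3-methylidene-2-(trimethylstannyl)octa-1,6-dien-4-ol | C=C(C(=C)[Sn](C)(C)C)C(CC=C(C)C)O
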